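In the cedar run, substrate stops falling at 88.0 %, the mean of its readings from 25.0 s on. Partner B, at 0.74 equiv, is less than partner A at 1.1 equiv, so the stall is taken as the end of partner B, the limiting reagent of cedar.

| setting | cedar | larch | elm | Wednesday's | Tuesday's | Monday's | Thursday's | Friday's |
|---|---|---|---|---|---|---|---|---|
| substrate | 0.13 M | 0.13 M | 0.17 M | 0.040 M | 0.13 M | 0.40 M | 0.13 M | 0.13 M |
| partner A | 1.1 equiv | 1.1 equiv | 1.1 equiv | 1.10 equiv | 2.20 equiv | 1.10 equiv | 1.10 equiv | 1.10 equiv |
| partner B | 0.74 equiv | 6.3 equiv | 2 equiv | 2.00 equiv | 1.00 equiv | 4.00 equiv | 2.00 equiv | 0.500 equiv |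
| capture agent | 2.6 mM | 2.6 mM | 2.6 mM | 4.00 mM | 2.60 mM | 5.00 mM | 2.60 mM | 2.00 mM |
| remark | run made earlier | run made earlier | run made earlier |  |  |  |  |  |
| time |  |  |  | 2.0 min | 2.0 min | 2.0 min | 2.0 min | 2.0 min |

| run | time / s | target / % | substrate / % |
|---|---|---|---|
| cedar | 12.0 | 2.1 | 91.1 |
| cedar | 25.0 | 2.1 | 88.6 |
| cedar | 40.0 | 2.2 | 88.3 |
| cedar | 50.0 | 2.9 | 87.6 |
| cedar | 60.0 | 5.1 | 88.2 |
| cedar | 80.0 | 8.0 | 87.5 |
| larch | 10.0 | 9.7 | 16.9 |
| larch | 15.0 | 14.8 | 7.4 |
| larch | 25.0 | 25.2 | 1.7 |
| larch | 40.0 | 33.2 | 0.1 |
| larch | 60.0 | 37.9 | 1.2 |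
| larch | 80.0 | 42.0 | 0 |
| elm | 10.0 | 5.4 | 63.2 |
| elm | 12.0 | 7.0 | 59.5 |
| elm | 25.0 | 16.0 | 45.4 |
| elm | 40.0 | 23.5 | 34.0 |
| elm | 80.0 | 35.3 | 23.3 |

(scatter of a reading: 1 percentage point)

- no earlier run changes the charge of capture agent; that part of a forecast is a guess

- all flasks from highest to lowest amount of target, in percent of the substrate charged, at 2.0 min (Wednesday's / Tuesday's / Monday's / Thursday's / Friday's)
- the amount of target, in percent of the substrate charged of the flask you put first, at 2.0 min
- the amount of target, in percent of the substrate charged of the flask you put last, at 2.0 min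

If substrate and partner A each react at a rate proportional to partner B and to themselves, partner B cancels from the ratio of their fractional losses. Let s and a be the fractions of substrate and partner A left. The selectivity factor σ, the ratio ln s / ln a, then stays constant through a flask. In cedar, the partner B not taken by substrate went to partner A, which leaves a = 43.6 %, so σ = 0.153, a reading with the scatter of the readings behind it.

Friday's has cedar's substrate and partner A with less partner B, and there are two ways to its substrate loss. The first is a plain share: cedar's substrate took an estimated 16.2 % of partner B, which puts Friday's loss at 8.08 %. The second puts that estimate into the balance, giving a = 61.9 %, and then applies σ, which gives a loss of 7.10 %. They part by about one scatter, and the plain share is the one that cheats. It is an average over the whole of cedar, where the reckoned partner A ends lower than in Friday's, and under this rule substrate's share grows as partner A thins.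

Target is drawn from the substrate lost, so that loss serves as an estimated ceiling on target, about 7.10 % for Friday's. The same reckoning puts the ceiling for Tuesday's at about 7.97 %. At the other end, Thursday's and Wednesday's hold partner B beyond partner A by 90.0 % of the substrate, and the excess in Monday's is larger than its substrate. Wednesday's runs at 0.308 of Thursday's substrate concentration and is expected to trail it, but its excess of partner B places it, as a judgement, above the ceiling for Tuesday's. The order reckoned here is therefore Monday's, Thursday's, Wednesday's, Tuesday's, Friday's, with Monday's own figure beyond this rule.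

The forecast gives Monday's > Thursday's > Tuesday's > Wednesday's > Friday's, with 50 % and 4 %, saying “Wednesday is dilute, but its 10% capture charge may help”, and so differs from this reckoning on Tuesday's and Wednesday's.

The flasks give Monday's > Thursday's > Wednesday's > Tuesday's > Friday's, with 59.3 % for Monday's and 2.59 % for Friday's.

    partner B + partner A → second intermediate (k = 1.85 L mol⁻¹ s⁻¹)
    open intermediate + second intermediate → target (k = 0.167 L mol⁻¹ s⁻¹)
    second intermediate + capture agent → trapped intermediate (k = 0.127 L mol⁻¹ s⁻¹)
    second intermediate → side product (k = 0.00733 s⁻¹)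
    substrate + partner B → open intermediate (k = 0.289 L mol⁻¹ s⁻¹)
    target ⇌ isomer of the product (K = 0.410, k = 0.0158 s⁻¹)

In Friday's, partner B at the start goes to partner A 7.0 times as fast as to substrate. At 2.00 min Friday's holds partner B at 0 %, partner A at 61 % of its charge and substrate at 93 %. Applied to that partner A, σ gives substrate at 92.7 %. The neighbour of Friday's with 1.20 equiv of partner B ends with partner A at 15 %, for which σ gives 74.8 %, and that flask holds substrate at 74.0 %.

(The data are simulated for an exercise, and the scatter is random.)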